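The trap I walked towards was to treat initiator as a reagent that buys a fixed count of turnovers.

| setting | birch | maple | flask |
|---|---|---|---|
| starting material | 0.010 M | 0.010 M | 0.010 M |
| gas | 2 mM (held) | 2 mM (held) | 2.0 mM (held) |
| initiator | 0.67 mol% | 1.5 mol% | 1 mol% |
| remark | run made earlier | run made earlier |  |
| time |  |  | 2.0 h |

| run | time / min | target / % | starting material / % |
|---|---|---|---|
| birch | 10.0 | 3.5 | 97.8 |
| birch | 30.0 | 15.0 | 86.0 |
| birch | 60.0 | 29.3 | 68.9 |
| birch | 80.0 | 41.3 | 60.7 |
| birch | 120 | 57.0 | 44.3 |
| maple | 10.0 | 3.8 | 95.5 |
| maple | 30.0 | 22.6 | 78.1 |
| maple | 60.0 | 46.1 | 51.1 |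
| maple | 80.0 | 63.8 | 37.6 |
| maple | 120 | 87.7 | 12.0 |

(scatter of a reading: 1 percentage point)

- percentages count the starting material that a species holds: one ended chains counts as two
- at the start none of partner is dissolved
- the analysis behind the earlier runs scatters by 1 percentage point, standard deviation
- steps that have been proposed: initiator -> 2 initiating radical; starting material + initiating radical -> capped initiator + first chain carrier; partner + first chain carrier -> target + second chain carrier; starting material + second chain carrier -> by-product + first chain carrier; first chain carrier -> ended carrier; 2 first chain carrier -> ended chains; gas <-> partner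

- how much target there is at 2.0 h, in percent of the starting material charged
- concentration of partner in solution at 2.0 h, in percent of saturation

So I first counted target per initiator charged, a crude chain length, at 120 min. Birch gave 85.1 turnovers, but maple gave 58.5, fewer, and the rule of thumb broke inside this very range.

The border showed in one ratio. From birch to maple the loading rose 2.24-fold, yet target rose 1.54-fold, close to the root of the loading, 1.50.

I therefore carried the root-turnover number: target as a fraction of the charge, divided by the square root of the initiator loading, at this time and with the other charges held. Birch read 6.96 and maple 7.16, with readings scattering by 1 percentage point. Their mean, 7.06, gave me 70.6 % target for the flask. I reckoned nothing for partner.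

The forecast, which read the same runs as “mostly bimolecular termination”, put target at 70 %, slightly below my figure, and partner at 77 % of saturation.

The flask gave 70.6 % target, with partner at 77.0 % of saturation.

    initiator → 2 initiating radical (k = 0.450 h⁻¹)
    starting material + initiating radical → capped initiator + first chain carrier (k = 1.90 × 10⁵ M⁻¹ s⁻¹)
    partner + first chain carrier → target + second chain carrier (k = 27000 M⁻¹ s⁻¹)
    starting material + second chain carrier → by-product + first chain carrier (k = 94000 M⁻¹ s⁻¹)
    first chain carrier → ended carrier (k = 1500 h⁻¹)
    2 first chain carrier → ended chains (k = 3.00 × 10⁶ M⁻¹ s⁻¹)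
    gas ⇌ partner, rate k7*(csat - [partner]) (kL = 6.50 h⁻¹)

At 2.00 h the flask still held 41 % of its initiator charge. Its own root-turnover number was 7.06. Carried to the neighbour charged with 0.6 mol% of initiator, my number gave 54.7 %, and that neighbour held 51.6 % target.

(The numbers in the tables are calculated with made-up constants, noise included.)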